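- Read the ring clock first.

| flask | starting material | activator | remark | time |
|---|---|---|---|---|
| alpha | 0.087 M | 2 equiv | run made earlier |  |
| gamma | 0.087 M | 4 equiv | run made earlier |  |
| Saturday's | 0.087 M | 2.00 equiv (fed, over 30 min) | all else is in the flask from the start; the feed brings no volume worth counting | 2.5 h |
| Friday's | 0.087 M | 2.00 equiv | everything together at the start | 2.5 h |
| Monday's | 0.087 M (fed, over 30 min) | 2.00 equiv | all else is in the flask from the start; the feed brings no volume worth counting | 2.5 h |

- alpha (time / h: ring / %, open dimer / %): 0.500: 22.4, 16.3; 1.00: 18.8, 14.8; 1.50: 14.6, 15.5; 2.00: 12.0, 15.4; 2.50: 10.0, 17.2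
- gamma (time / min: ring / %, open dimer / %): 1.33: 1.3, 6.2; 2.50: 4.3, 8.2; 4.00: 7.7, 9.7; 8.00: 15.4, 8.6; 15.0: 21.5, 11.1

(readings scatter by 1 percentage point)

* the flask that comes out highest in share of ring in ring plus open dimer, or "all alike" when all lie within 1.5 percentage points (Saturday's / Friday's / Monday's / all alike)
* share of ring in ring plus open dimer at the end, Saturday's
* share of ring in ring plus open dimer at the end, Friday's
* share of ring in ring plus open dimer at the end, Monday's

- percentages count the starting material that a species holds: one open dimer counts as two
- what was read earlier has a scatter of 1 percentage point, one standard deviation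

- In alpha, ring falls from 22.4% at 0.500 h to 10.0% at 2.50 h, while open dimer goes from 16.3% to 17.2%, a change inside the scatter of 1 percentage point. So the share of ring, our selectivity, is a moving number: one product holds and the other leaks.
- A first-order loss has a constant, the logarithm of the fall divided by the time, here 0.403 h⁻¹. The ring clock, the time in which ring halves once its supply has stopped, is ln of two over that constant: 1.72 h, a reading with the scatter in it.
- That is the late end. A feed closing at 30 min leaves 1.16 half-lives, for Saturday's and Monday's alike. That carries a fraction forward, not an amount, and the earlier runs do not read ring in a fed flask, so alpha's final ring is a rough stand-in of ours.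
- The early end is open dimer. Gamma, with 4 equiv of activator, holds 11.1% against alpha's 16.3%, so we take activator in excess of starting material to hold open dimer down.
- Joining the ends, our Friday's, alpha's recipe, gives 36.8%. Our Monday's, with that stand-in for ring and gamma's open dimer, gives 47.4%, a rough estimate. Saturday's, which starts short of activator, should land below Friday's.
- The forecast says Monday's, with 41% for Saturday's, 38.5% for Friday's and 45% for Monday's, and it agrees that “ring decays independently”. It puts Saturday's above Friday's, where we put it below.
- The flasks give Monday's as highest, at 56.6%, then Friday's at 38.0% and Saturday's at 29.8%.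

    starting material + activator → activated form (k = 2.90 M⁻¹ min⁻¹)
    activated form → side product (k = 0.0710 min⁻¹)
    ring → over-reaction product (k = 0.00710 min⁻¹)
    starting material + activated form → open dimer (k = 1.30 M⁻¹ min⁻¹)
    starting material ⇌ dormant form (K = 21.0, k = 0.0380 min⁻¹)
    activated form → ring (k = 0.0370 min⁻¹)

- Monday's is not at rest at 2.5 h. From its 20.0% of ring at 1.25 h, the clock gives 12.1% at the end, and the flask holds 12.1%. On Saturday's, 11.8% at the same time reckons to 7.15%, and the flask holds 7.90%. Left until 25.0 h, Monday's keeps 9.27% of open dimer while ring drops to 0.0827%, so its share falls to 0.884%. Saturday's keeps 18.7% of open dimer, and its share falls to 1.64%.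

The earlier runs and the new flask were generated by integration for substances that don't exist; noise was put on by code.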